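Numbering used for the target and all intermediates: C1 octyl-bearing cyclobutane CH, C2, C3=C4, C5 tertiary carbinol, C6(CO2H)=C7, C8 CHOH, C9, C10 (CH2), C11, C12, C13. Ring A = C2-C3-C4-C5-C13-C12, ring B = C5-C6-C7-C8-C9-C13, ring C = C9-C10-C11-C12-C13, ring D = C1-C2-C12-C11.
Endgame: the acid comes from a tetracyclic C8 ketone by C6=C7 dehydrogenation, C8 reduction with Mitsunobu inversion, and ester cleavage.
Key disconnection: rings C and D are cut together at C9–C10, C11–C12 and C1–C2. This leads back to a bicyclic (rings A and B) β-keto ester in which the whole C10-C11-C1-octyl unit hangs on C9 as a temporary (E)-undec-2-enyl ester that leaves as CO2.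
Enabling feature: rings C and D form a bicyclo[3.2.0]heptane whose cyclobutane carbon C2 carries the ring A alkene C3=C4. This vinylcyclobutane is the retron of a 1,3-diene/alkene [2+2] across C12=C2 and C11=C1. C9 lies α to the carbinol carbon C8 (a latent ketone), so an enolate at C9 can accept C10.
Ring order: A (dearomatised phenol, para-quinol), then B (desymmetrising Michael addition C9→C13), then C and D in one operation. The C6 ester centre is set first, helps to relay chirality, and is erased when C6=C7 is made.

Key step: step 10

Assumption: the sense of induction drawn for the chiral diene ligand (step 1) and for the cinchona urea (step 6) is taken as the matched pair that leads to the shown enantiomer. If either proves opposite, the mirror-image ligand or the pseudo-enantiomeric quinidine urea is used and nothing else changes.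

Step 1
Reactants: 1 4-hydroxyphenylboronic acid; 2 dimethyl fumarate
Product: 3 dimethyl (R)-2-(4-hydroxyphenyl)succinate
Conditions: [RhCl(C2H4)2]2 (1.5 mol %), (S,S)-2,5-diphenylbicyclo[2.2.2]octa-2,5-diene (3.3 mol %), KOH (10 mol %), dioxane/H2O 10:1, 30 °C
Reagents that add atoms: none
Why: Hayashi–Miyaura rhodium-catalysed asymmetric 1,4-addition of an arylboronic acid to a fumarate, in which the chiral diene fixes the face of aryl transfer and sets C6 as R, while the symmetric acceptor removes any regiochemical question.

Step 2
Reactants: 3 dimethyl (R)-2-(4-hydroxyphenyl)succinate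
Product: 4 (R)-3-(4-hydroxyphenyl)-4-methoxy-4-oxobutanoic acid
Conditions: Me3SnOH (2.5 equiv), 1,2-dichloroethane, 60 °C; 1 M HCl work-up
Reagents that add atoms: trimethyltin hydroxide C[Sn](C)(C)O
Why: Near-neutral trimethyltin hydroxide ester cleavage should attack the unhindered CH2CO2Me ester faster than the α-aryl-branched one and should not epimerise C6.

Step 3
Reactants: 5 Meldrum's acid; 6 (E)-undec-2-en-1-ol
Product: 7 mono-(E)-undec-2-enyl malonate
Conditions: toluene, 110 °C
Reagents that add atoms: none
Why: Thermal alcoholysis of Meldrum's acid opens the dioxanedione with loss of acetone and gives the malonic half ester; no stereocentre is involved and the E alkene is untouched.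

Step 4
Reactants: 4 (R)-3-(4-hydroxyphenyl)-4-methoxy-4-oxobutanoic acid; 7 mono-(E)-undec-2-enyl malonate
Product: 9 1-methyl 6-[(E)-undec-2-enyl] (R)-2-(4-hydroxyphenyl)-4-oxohexanedioate, via acyl imidazolide 8 (not isolated)
Conditions: CDI (1.05 equiv), THF, 23 °C; then 7 (1.5 equiv), MgCl2 (1.5 equiv), Et3N (3.2 equiv), MeCN/THF, 23 °C; 1 M HCl
Reagents that add atoms: 1,1'-carbonyldiimidazole O=C(n1ccnc1)n1ccnc1
Why: Masamune–Brooks decarboxylative Claisen condensation of a magnesium malonate half ester with an acyl imidazolide: the acid is activated much faster than the phenol, any aryl ester formed is itself an acyl donor, and the mild base should leave C6 intact.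

Step 5
Reactants: 9 1-methyl 6-[(E)-undec-2-enyl] (R)-2-(4-hydroxyphenyl)-4-oxohexanedioate
Product: 10 para-quinol 1-methyl 6-[(E)-undec-2-enyl] (R)-2-(1-hydroxy-4-oxocyclohexa-2,5-dienyl)-4-oxohexanedioate
Conditions: PhI(OAc)2 (1.1 equiv), MeCN/H2O 3:1, 0 °C
Reagents that add atoms: water O
Why: Hypervalent-iodine oxidative dearomatisation of a para-alkylphenol with water as the nucleophile gives the para-quinol; C5 is not yet stereogenic because its two enone arms are constitutionally identical.

Step 6
Reactants: 10 para-quinol β-keto ester
Product: 11 cis-fused bicyclic enone β-keto ester (rings A and B; 5-OH and 13-H cis)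
Conditions: quinine-derived 9-epi-amino N-[3,5-bis(trifluoromethyl)phenyl]urea (10 mol %), toluene, −20 °C
Reagents that add atoms: none
Why: Desymmetrising intramolecular Michael addition (6-exo-trig) under bifunctional tertiary amine/urea catalysis, in which the tether delivers C9 to C13 anti to 5-OH (cis fusion), the catalyst and the matched R centre at C6 (ester equatorial in the chair-like transition state, axial attack on ring A) select one diastereotopic enone arm and so set C5 and C13, and C9 stays epimerisable.

Step 7
Reactants: 11 cis-fused bicyclic enone β-keto ester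
Product: 12 5-O-triethylsilyl ether of 11
Conditions: TESOTf (1.3 equiv), 2,6-lutidine, CH2Cl2, −78 to 0 °C; aqueous citric acid wash
Reagents that add atoms: triethylsilyl trifluoromethanesulfonate CC[Si](CC)(CC)OS(=O)(=O)C(F)(F)F
Why: Silyl triflate silylation of a hindered tertiary alcohol blocks later dehydration, lactonisation onto the C9 ester and retro-aldol cleavage, and any enol silyl ether of the β-keto ester falls off in the mild acid wash.

Step 8
Reactants: 12 5-O-triethylsilyl ether
Product: 13 C2 allylic alcohol (2-OH on the face of the C13–C9 bond)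
Conditions: NaBH4 (1.0 equiv), CeCl3·7H2O (1.1 equiv), MeOH/CH2Cl2, −78 °C
Reagents that add atoms: none
Why: Luche 1,2-reduction takes the ring A enone, while the largely enolised cyclic β-keto ester is inert at −78 °C; hydride arrives anti to the axial C13–C9 bond, and the new centre at C2 is removed in the next step.

Step 9
Reactants: 13 C2 allylic alcohol
Product: 14 bicyclic 5-silyloxycyclohexa-1,3-diene β-keto ester (ring A diene C12=C2–C3=C4)
Conditions: Ph2S[OC(CF3)2Ph]2 (Martin sulfurane, 1.5 equiv), CH2Cl2, 0 °C
Reagents that add atoms: none
Why: Martin sulfurane dehydration is a neutral E2-type elimination of the only free alcohol, and C12–H is the only β-hydrogen available (C5 is quaternary), so only the conjugated ring A diene can form without acid that would aromatise it.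

Step 10
Reactants: 14 bicyclic cyclohexadiene (E)-undec-2-enyl β-keto ester
Product: 16 tetracyclic C8 ketone (rings A to D), via C9-allyl ketone 15 (not isolated)
Conditions: Pd(PPh3)4 (5 mol %), [Ir(dF(CF3)ppy)2(dtbbpy)]PF6 (1 mol %), degassed MeCN (0.01 M), 23 °C, dark until CO2 evolution stops, then 450 nm LEDs, same flask
Reagents that add atoms: none
Why: Proposed new method: in the dark phase zerovalent palladium ionises the allylic ester, the β-keto carboxylate and the π-allyl fragment recombine at the unsubstituted allyl terminus and CO2 leaves (Tsuji–Saegusa decarboxylative allylation, the catalytic Carroll reaction), which forms C9–C10 and places the E alkene C11=C1 of 15 three atoms from the diene terminus C12; under blue light the iridium sensitiser (triplet energy about 61 kcal/mol) excites only the ring A cyclohexadiene (about 52 kcal/mol; isolated alkene, ketone and esters lie far higher), C12 adds to C11 and the 1,4-biradical closes C1–C2. The closest known reaction types are these two (decarboxylative allylation of allyl β-keto esters; visible-light triplet-sensitised intramolecular [2+2] of 1,3-dienes with tethered alkenes), π-allylpalladium and iridium photocatalysts are known to tolerate each other in dual catalysis, and only their relay in one flask on a 5-silyloxycyclohexa-1,3-diene is new. Ring C closes 5-exo-trig (rule of five for a 1,6-diene) and ring D closes by recombination of the secondary alkyl radical C1 with the nearer terminus C2 of the allyl radical C2–C3–C4 after intersystem crossing, which leaves C3=C4 in place. C9 is an epimerisable α-keto centre that settles with the allyl group equatorial and trans to C12 in the ring B chair that holds C12, the C6 ester and the silyloxy group equatorial; in this conformer C9 is axial on ring A, so the tether reaches only the face of C12=C2 anti to the silyloxy group, which fixes C12, and the cis fusion demanded by a five- and a four-membered ring fixes C11 and C2. C1 follows from the E geometry of the alkene (octyl trans to C10) and, should the biradical rotate, from closure with the octyl chain on the convex face, both leading to the same configuration. The step needs linear over branched allylation (secured by PPh3-ligated palladium and the unhindered CH2 terminus), energy transfer to the diene alone (secured by the triplet energy gap, with high dilution against dimerisation) and four- over six-membered biradical closure (favoured by the proximity of C2).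

Step 11
Reactants: 16 tetracyclic C8 ketone
Product: 17 tetracyclic enone ester (C6=C7 conjugated with C8=O and CO2Me)
Conditions: LiN(iPr)2 (1.2 equiv), THF, −78 °C; N-tert-butylbenzenesulfinimidoyl chloride (1.3 equiv), −78 °C
Reagents that add atoms: none
Why: Mukaiyama one-pot dehydrogenation: kinetic deprotonation occurs at the CH2 C7 rather than at the ring-fusion CH C9, sulfur is attached at C7 and leaves together with the activated C6–H, which erases the auxiliary centre C6 and leaves C9 untouched.

Step 12
Reactants: 17 tetracyclic enone ester
Product: 19 8-epi diol methyl ester (8-OH trans to 5-OH), via TES-protected 8-epi alcohol 18 (not isolated)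
Conditions: NaBH4, CeCl3·7H2O, MeOH, −78 °C; then 1 M HCl to pH 2, 0 °C
Reagents that add atoms: none
Why: Luche 1,2-reduction with axial hydride attack from the open face that carries 13-H should give the equatorial 8-epi alcohol reliably, and the dilute acid quench removes the tertiary triethylsilyl ether in the same flask.

Step 13
Reactants: 19 8-epi diol methyl ester
Product: 20 8-O-(4-nitrobenzoate) with the natural C8 configuration
Conditions: 4-nitrobenzoic acid, PPh3, DIAD, THF, 0 to 23 °C
Reagents that add atoms: 4-nitrobenzoic acid O=C(O)c1ccc(cc1)[N+](=O)[O-]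
Why: Mitsunobu inversion (SN2 from the open face) sets C8 with oxygen cis to 5-OH; the tertiary 5-OH does not react, and SN2' attack is disfavoured at the fully substituted, ester-bearing C6.

Step 14
Reactants: 20 8-O-(4-nitrobenzoate) methyl ester
Product: 21 target acid CNP0106718.3
Conditions: LiOH·H2O (6 equiv), THF/MeOH/H2O, 23 to 40 °C; 1 M HCl to pH 3
Reagents that add atoms: lithium hydroxide [Li+].[OH-]
Why: Saponification by acyl–oxygen cleavage removes both esters without touching any C–O stereocentre, and the E relation of CO2H and C8 across C6=C7 excludes lactonisation.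

Compound list
1 | 4-hydroxyphenylboronic acid | OB(O)c1ccc(O)cc1 | starting material
2 | dimethyl fumarate | COC(=O)/C=C/C(=O)OC | starting material
3 | dimethyl (R)-2-(4-hydroxyphenyl)succinate | COC(=O)C[C@@H](C(=O)OC)c1ccc(O)cc1 | intermediate
4 | (R)-3-(4-hydroxyphenyl)-4-methoxy-4-oxobutanoic acid | OC(=O)C[C@@H](C(=O)OC)c1ccc(O)cc1 | intermediate
5 | Meldrum's acid (2,2-dimethyl-1,3-dioxane-4,6-dione) | CC1(C)OC(=O)CC(=O)O1 | starting material
6 | (E)-undec-2-en-1-ol | CCCCCCCC/C=C/CO | starting material
7 | mono-(E)-undec-2-enyl malonate (3-oxo-3-[(E)-undec-2-enyloxy]propanoic acid) | CCCCCCCC/C=C/COC(=O)CC(=O)O | intermediate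
8 | acyl imidazolide of 4, methyl (R)-2-(4-hydroxyphenyl)-4-(imidazol-1-yl)-4-oxobutanoate | O=C(C[C@@H](C(=O)OC)c1ccc(O)cc1)n1ccnc1 | intermediate
9 | 1-methyl 6-[(E)-undec-2-enyl] (R)-2-(4-hydroxyphenyl)-4-oxohexanedioate | CCCCCCCC/C=C/COC(=O)CC(=O)C[C@@H](C(=O)OC)c1ccc(O)cc1 | intermediate
10 | para-quinol, 1-methyl 6-[(E)-undec-2-enyl] (R)-2-(1-hydroxy-4-oxocyclohexa-2,5-dienyl)-4-oxohexanedioate | CCCCCCCC/C=C/COC(=O)CC(=O)C[C@@H](C(=O)OC)C1(O)C=CC(=O)C=C1 | intermediate
11 | cis-fused bicycle: ring A C2(=O)-C3=C4-C5(OH)-C13H-C12H2, ring B C5-C6H(CO2Me)-C7H2-C8(=O)-C9H(CO2-undecenyl)-C13; 5-OH cis to 13-H, 6-CO2Me trans to 5-OH, 9-ester trans to C12 | CCCCCCCC/C=C/COC(=O)[C@@H]1C(=O)C[C@@H](C(=O)OC)[C@@]2(O)C=CC(=O)C[C@@H]12 | intermediate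
12 | 5-O-triethylsilyl ether of 11 | CCCCCCCC/C=C/COC(=O)[C@@H]1C(=O)C[C@@H](C(=O)OC)[C@@]2(O[Si](CC)(CC)CC)C=CC(=O)C[C@@H]12 | intermediate
13 | C2 allylic alcohol of 12 (2-OH trans to 5-OTES) | CCCCCCCC/C=C/COC(=O)[C@@H]1C(=O)C[C@@H](C(=O)OC)[C@@]2(O[Si](CC)(CC)CC)C=C[C@@H](O)C[C@@H]12 | intermediate
14 | bicyclic ring A cyclohexa-1,3-diene (C12=C2-C3=C4), 5-OTES, C8/C9 (E)-undec-2-enyl β-keto ester, 6-CO2Me | CCCCCCCC/C=C/COC(=O)[C@@H]1C(=O)C[C@@H](C(=O)OC)[C@@]2(O[Si](CC)(CC)CC)C=CC=C[C@@H]12 | intermediate
15 | C9-[(E)-undec-2-enyl] C8 ketone, allyl group trans to C12, otherwise as 14 | CCCCCCCC/C=C/C[C@@H]1C(=O)C[C@@H](C(=O)OC)[C@@]2(O[Si](CC)(CC)CC)C=CC=C[C@@H]12 | intermediate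
16 | tetracyclic C8 ketone, rings A to D with target configuration at C1, C2, C5, C9, C11, C12, C13; 5-OTES, 6-H/CO2Me | CCCCCCCC[C@H]1[C@@H]2C=C[C@]3(O[Si](CC)(CC)CC)[C@H](C(=O)OC)CC(=O)[C@H]4C[C@H]1[C@H]2[C@@H]43 | intermediate
17 | tetracyclic enone ester, C6(CO2Me)=C7-C8(=O), 5-OTES | CCCCCCCC[C@H]1[C@@H]2C=C[C@]3(O[Si](CC)(CC)CC)C(C(=O)OC)=CC(=O)[C@H]4C[C@H]1[C@H]2[C@@H]43 | intermediate
18 | 8-epi allylic alcohol, 5-OTES (8-OH trans to 5-O) | CCCCCCCC[C@H]1[C@@H]2C=C[C@]3(O[Si](CC)(CC)CC)C(C(=O)OC)=C[C@H](O)[C@H]4C[C@H]1[C@H]2[C@@H]43 | intermediate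
19 | 8-epi diol methyl ester | CCCCCCCC[C@H]1[C@@H]2C=C[C@]3(O)C(C(=O)OC)=C[C@H](O)[C@H]4C[C@H]1[C@H]2[C@@H]43 | intermediate
20 | 8-O-(4-nitrobenzoyl) methyl ester with natural C8 configuration (8-O cis to 5-OH) | CCCCCCCC[C@H]1[C@@H]2C=C[C@]3(O)C(C(=O)OC)=C[C@@H](OC(=O)c5ccc(cc5)[N+](=O)[O-])[C@H]4C[C@H]1[C@H]2[C@@H]43 | intermediate
21 | CNP0106718.3, tetracyclic dihydroxy acid | CCCCCCCC[C@H]1[C@@H]2C=C[C@]3(O)C(C(=O)O)=C[C@@H](O)[C@H]4C[C@H]1[C@H]2[C@@H]43 | target

Total step count: 14. Longest linear sequence: 13 (steps 1, 2 and 4 to 14; step 3 is a one-step side branch).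

Steps most likely to fail

Step 10.
- What may go wrong: allyl scrambling between molecules during the palladium phase; quenching or decomposition of one catalyst by the other; closure of the triplet biradical at the remote allyl terminus (formal [4+2]); diene dimerisation; loss of silanol with aromatisation of ring A.
- Fallback (known chemistry only), from 14 back to 16: 14 is treated with Pd(PPh3)4 alone in THF (Tsuji–Saegusa decarboxylative allylation). Ketone 15 is isolated and equilibrated with catalytic DBU to the trans isomer.
- It is then reduced with LiBH(s-Bu)3 by equatorial attack to the C8 axial alcohol of the allyl ketone F1. This removes the ketone chromophore and offers a hydroxyl ligand for copper.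
- Salomon–Kochi photocycloaddition of the ground-state copper–bis(alkene) complex ((CuOTf)2·C6H6, Et2O, 254 nm) avoids a free triplet biradical and should give the tetracyclic C8 alcohol F2. Dess–Martin oxidation returns 16.

Step 5.
- What may go wrong: capture of the electrophilic dearomatised intermediate by the enol of the β-keto ester (spirocyclisation) instead of by water, or oxidation at the active methylene.
- Fallback, from 9 back to 10: the cationic manifold is abandoned for singlet-oxygen chemistry. Dye-sensitised photooxygenation (O2, tetraphenylporphyrin, visible light, CHCl3) adds oxygen para to the phenol and gives the para-hydroperoxy dienone F3. Me2S then reduces F3 to 10.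

Step 6.
- What may go wrong: erosion of arm selectivity by an uncatalysed background cyclisation, and diversion through hemiketalisation of the free tertiary alcohol with the C8 ketone followed by oxa-Michael addition.
- Fallback, from 10 back to 12: the order of events and the control element are changed. The quinol is silylated first (TESOTf, 2,6-lutidine) to the silyl-protected quinol β-keto ester F4.
- Ring B is then closed under reversible, substrate-controlled conditions (Cs2CO3, 0.2 equiv, MeCN, 0 °C). The C6 centre alone then selects the arm through the chair with an equatorial ester, and the minor diastereomer is removed by chromatography. This route enters the main line directly at 12.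

Further compounds
F1 | step 10 | C8 axial alcohol of allyl ketone 15 (8-OH cis to the C9 allyl group) | CCCCCCCC/C=C/C[C@@H]1[C@H](O)C[C@@H](C(=O)OC)[C@@]2(O[Si](CC)(CC)CC)C=CC=C[C@@H]12
F2 | step 10 | tetracyclic C8 alcohol corresponding to 16 | CCCCCCCC[C@H]1[C@@H]2C=C[C@]3(O[Si](CC)(CC)CC)[C@H](C(=O)OC)C[C@@H](O)[C@H]4C[C@H]1[C@H]2[C@@H]43
F3 | step 5 | para-hydroperoxy dienone corresponding to 10 | CCCCCCCC/C=C/COC(=O)CC(=O)C[C@@H](C(=O)OC)C1(OO)C=CC(=O)C=C1
F4 | step 6 | O-triethylsilyl ether of para-quinol 10 | CCCCCCCC/C=C/COC(=O)CC(=O)C[C@@H](C(=O)OC)C1(O[Si](CC)(CC)CC)C=CC(=O)C=C1
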